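**Plan**
1. Cuts: C11–C12 (two C15 halves, joined last by alkyl–alkyl Suzuki–Miyaura coupling); C9=C11 and C9′=C12 (methylenation of C9 ketones); in ring A, C1–C2 and C3–C4 (a two-carbon alkyne unit = C2–C3); C10–C1 and C10–CH3 (enolate chemistry).
2. Forward: ring B of both halves is (R)-carvone (C5–C10, the C8 methyl, and the isopropenyl group = C4 with its two methyls). C10 is made quaternary, ring A is closed onto ring B in one palladium cascade, enedione 10 feeds both halves, and the halves are united in the last step.
3. Enabling feature: C10 is quaternary, so an alkylpalladium at C1 cannot β-eliminate, and C4 is a gem-dimethyl quaternary carbon, which is what an isopropenyl carbon becomes after carbopalladation and hydride capture. C1–I, the C5 isopropenyl group and an alkyne can therefore close ring A 6-exo in one operation.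
4. Stereochemistry: C5 from carvone; C10 by aldol anti to the isopropenyl group; C3 and C3′ by equatorial hydride delivery (axial 3α-OH); C8′ by equilibration next to the C9′ ketone; C9 and C9′ by hydroboration anti to the axial C10 methyl.

Key step: step 4

Numbering: each half is numbered like a steroid A/B system (ring A = C1–C5 and C10; ring B = C5–C10; gem-dimethyl on C4, angular methyl on C10, a methyl on C8). C11 is the CH2 on C9 of the unsaturated half, C12 the CH2 on C9′ of the saturated (primed) half, and α is the face opposite the C10 methyl. Monocycles 1–6 carry carvone numbering; carvone C6, C1, C2, C3, C4, C5 and the isopropenyl carbon become C10, C9, C8, C7, C6, C5 and C4.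

Remark on configuration: the SMILES is read as 5α-H, 10β-CH3 and 9α-H in both halves, an axial 3α-OH in both halves, and an equatorial 8′α-methyl trans to the C9′ side chain; the route is planned for this.

**Step 1**
Reactants: 1 (R)-(−)-carvone
Product: 3 6-methylcarvone (mixture of C6 epimers), via lithium dienolate 2 (not isolated)
Conditions: LiN(i-Pr)2, THF, −78 °C; MeI, −78 to 0 °C
Reagents that add atoms: iodomethane, CI
Why: Kinetic deprotonation of the enone at C6 (α′) and C-methylation of the cross-conjugated lithium dienolate (enolate alkylation) should give 3; the new centre forms as an epimer mixture that is erased again in step 2.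

**Step 2**
Reactants: 3 6-methylcarvone
Product: 5 6-(hydroxymethyl)-6-methylcarvone (CH2OH trans to isopropenyl), via lithium enolate 4 (not isolated)
Conditions: LiN(i-Pr)2, THF, −78 °C; CH2O (gas), −78 to −40 °C; aq. NH4Cl
Reagents that add atoms: formaldehyde, C=O
Why: Aldol addition of the fully substituted lithium enolate to formaldehyde should occur on the face anti to the adjacent isopropenyl group, so that CH2OH (future C1) is trans and CH3 (future angular methyl) cis to it, which sets C10.

**Step 3**
Reactants: 5 6-(hydroxymethyl)-6-methylcarvone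
Product: 6 6-(iodomethyl)-6-methylcarvone
Conditions: I2, PPh3, imidazole, toluene, 80 °C
Reagents that add atoms: iodine, II
Why: Appel-type iodination should convert the neopentyl primary alcohol into the iodide, the quaternary neighbour excluding elimination and the near-neutral medium disfavouring retro-aldol loss of formaldehyde.

**Step 4**
Reactants: 6 6-(iodomethyl)-6-methylcarvone; 7 ethynyltrimethylsilane
Product: 8 bicyclic vinylsilane enone (ring A closed; SiMe3 on C3 of a C2=C3 double bond; gem-dimethyl C4)
Conditions: Pd(PPh3)4 (10 mol %), 7 (5 equiv), HCO2Na, DMF, 90 °C, sealed tube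
Reagents that add atoms: none
Why: Proposed new method: zerovalent palladium should add oxidatively to the neopentyl C1–I bond (by iodine-atom abstraction and recombination or by displacement), giving an alkylpalladium that cannot β-hydride eliminate because C10 is quaternary; it carbopalladates the alkyne syn, C1 going to the unsubstituted carbon (C2) and palladium to the silyl-bearing carbon (C3), as silylalkynes do in Larock-type annulations. The alkenylpalladium, held cis to the C1 tether, then inserts the isopropenyl group in a 6-exo-trig Heck cyclisation that forms C3–C4 and ring A, and the resulting CH2–Pd on the new quaternary C4 again has no β-hydrogen and is reduced by formate (loss of CO2) to the second C4 methyl. The closest known reaction types are the alkyl Heck reaction of unactivated alkyl iodides, the carboannulation of alkynes by organopalladium halides carrying a pendant alkene, and reductive Heck cyclisation with formate as hydride source; new here is starting such a cascade from an alkyl iodide with an intermolecular alkyne insertion. No stereocentre is created (C4 becomes a gem-dimethyl carbon, C3 is sp2), and the trans ring fusion is inherited from C5 (carvone) and C10 (step 2), whose isopropenyl and CH2I groups are trans-diequatorial on ring B and can be bridged. The step needs alkyne insertion to outrun formate reduction of the first alkylpalladium (excess alkyne, sparingly soluble HCO2Na), the silicon-directed regiochemistry of insertion, and exo closure onto the isopropenyl group and not onto the electron-poor, more distant enone carbons.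

**Step 5**
Reactants: 8 bicyclic vinylsilane enone
Product: 10 enedione (7-ene-3,9-dione), via epoxysilane 9 (not isolated)
Conditions: mCPBA, NaHCO3, CH2Cl2, 0 °C to rt; then H2SO4, MeOH–H2O, 50 °C
Reagents that add atoms: 3-chloroperoxybenzoic acid, OOC(=O)c1cccc(Cl)c1; water, O
Why: Peracid epoxidation should occur only at the electron-rich vinylsilane (the enone alkene is electron-poor); aqueous acid then hydrolyses the α,β-epoxysilane to the 2,3-diol, which loses Me3SiOH in a Peterson-type elimination to the C3 enol, the classical vinylsilane-to-ketone unmasking that places the carbonyl on the carbon that bore silicon and forms no stereocentre.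

**Step 6**
Reactants: 10 enedione
Product: 12 ketol (3α-hydroxy-8α-methyl 9-ketone), via dilithium enolate alkoxide 11 (not isolated)
Conditions: LiBH(s-Bu)3 (3 equiv), THF, −78 to 0 °C; H2O; then NaOMe, MeOH, rt
Reagents that add atoms: none
Why: LiBH(s-Bu)3 should add hydride 1,4 to the β-unsubstituted enone (giving the C9 enolate) and, from the equatorial direction, to the hindered C3 ketone to give the axial 3α-alcohol; methoxide then equilibrates C8′ next to the C9′ ketone to the equatorial 8′α-methyl, which avoids the 1,3-diaxial contact with the C10′ methyl.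

**Step 7**
Reactants: 12 ketol
Product: 13 9′-methylene alcohol
Conditions: Ph3PCH3Br, KOt-Bu, toluene, 100 °C
Reagents that add atoms: methyltriphenylphosphonium bromide, C[P+](c1ccccc1)(c1ccccc1)c1ccccc1.[Br-]
Why: Wittig methylenation with excess ylide at elevated temperature is the standard way to methylenate a hindered α,α′-branched cyclohexanone, and C8′ is already the thermodynamic epimer, so the basic medium cannot erode it.

**Step 8**
Reactants: 13 9′-methylene alcohol
Product: 15 diol (9′β-hydroxymethyl-3′α-ol), via bis-boryl adduct 14 (not isolated)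
Conditions: 9-BBN-H (2.5 equiv), THF, 65 °C; then NaOH, H2O2, 0 °C to rt
Reagents that add atoms: hydrogen peroxide, OO
Why: Hydroboration–oxidation: 9-BBN should place boron on the terminal carbon and deliver hydrogen to C9′ from the α face, anti to the axial C10′ methyl, so that the CH2OH group is β (equatorial) and trans to the 8′α-methyl.

**Step 9**
Reactants: 15 diol
Product: 16 iodo alcohol (9′β-iodomethyl-3′α-ol)
Conditions: I2, PPh3, imidazole, CH2Cl2, 0 °C to rt
Reagents that add atoms: iodine, II
Why: Appel iodination should be selective for the primary alcohol over the hindered axial secondary alcohol at C3′.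

**Step 10**
Reactants: 10 enedione
Product: 19 dienone (9-methylene-7-en-3-one), via silyl enol ether 17 (not isolated), via silyl enol ether triene 18 (not isolated)
Conditions: LiN(i-Pr)2, THF, −78 °C; Me3SiCl; Ph3P=CH2 (from Ph3PCH3Br, KOt-Bu), THF, 0 to 60 °C; then K2CO3, MeOH, rt
Reagents that add atoms: methyltriphenylphosphonium bromide, C[P+](c1ccccc1)(c1ccccc1)c1ccccc1.[Br-]
Why: The only carbonyl with an α-hydrogen (C3, through C2–H) is masked in the flask as its trimethylsilyl enol ether, so that the Wittig ylide can only methylenate the C9 enone carbonyl, and methanolysis returns the C3 ketone.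

**Step 11**
Reactants: 19 dienone
Product: 20 dienol (9-methylene-7-en-3α-ol)
Conditions: LiBH(s-Bu)3, THF, −78 °C; H2O
Reagents that add atoms: none
Why: Equatorial hydride delivery from the bulky borohydride to the 4,4-dimethyl-3-ketone should give the axial 3α-alcohol, the unconjugated carbonyl being the only group that reacts.

**Step 12**
Reactants: 20 dienol; 16 iodo alcohol
Product: 22 target CNP0194061.3, via bis-boryl adduct 21 (not isolated)
Conditions: 20, 9-BBN-H (2.2 equiv), THF, 60 °C; then 16, NiCl2·glyme (10 mol %), trans-N,N′-dimethylcyclohexane-1,2-diamine, KOt-Bu, i-BuOH, dioxane, rt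
Reagents that add atoms: none
Why: 9-BBN should hydroborate the 1,1-disubstituted terminus of the diene from the α face (anti to the C10 methyl), which sets 9α-H with C11 β; the B-alkyl-9-BBN is then joined to the primary iodide by a nickel-catalysed alkyl–alkyl Suzuki–Miyaura coupling, whose radical-type activation of the C–I bond tolerates β-branching and free hydroxyl groups.

**Compound list**
1 | (R)-(−)-carvone, (5R)-2-methyl-5-(prop-1-en-2-yl)cyclohex-2-en-1-one | CC1=CC[C@H](CC1=O)C(C)=C | starting material
2 | lithium dienolate of 1 (C6=C1–OLi, C2=C3) | CC1=CC[C@H](C=C1[O-])C(C)=C.[Li+] | intermediate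
3 | 6-methylcarvone, mixture of C6 epimers | CC1=CC[C@H](C(C)C1=O)C(C)=C | intermediate
4 | lithium dienolate of 3 (C6=C1–OLi) | CC1=CC[C@H](C(C)=C1[O-])C(C)=C.[Li+] | intermediate
5 | 6-(hydroxymethyl)-6-methylcarvone; at C6 the CH2OH is trans and the CH3 cis to the C5 isopropenyl group | CC1=CC[C@@H](C(C)=C)[C@](C)(CO)C1=O | intermediate
6 | 6-(iodomethyl)-6-methylcarvone, same configuration as 5 | CC1=CC[C@@H](C(C)=C)[C@](C)(CI)C1=O | intermediate
7 | ethynyltrimethylsilane | C#C[Si](C)(C)C | starting material
8 | 4,4,8,10-tetramethyl-3-(trimethylsilyl)-trans-bicyclo[4.4.0]deca-2,7-dien-9-one (steroid-type locants; 5α-H, 10β-CH3) | CC1=CC[C@H]2C(C)(C)C([Si](C)(C)C)=CC[C@]2(C)C1=O | intermediate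
9 | 2,3-epoxide of 8 (α,β-epoxysilane, either face) | CC1=CC[C@H]2C(C)(C)C3(OC3C[C@]2(C)C1=O)[Si](C)(C)C | intermediate
10 | 4,4,8,10-tetramethyl-trans-decal-7-ene-3,9-dione (5α-H, 10β-CH3) | CC1=CC[C@H]2C(C)(C)C(=O)CC[C@]2(C)C1=O | intermediate
11 | dilithium salt: C8=C9 enolate and 3α-alkoxide | [O-]C1=C(C)CC[C@H]2C(C)(C)[C@H]([O-])CC[C@]12C.[Li+].[Li+] | intermediate
12 | 3α-hydroxy-4,4,8α,10β-tetramethyl-trans-decalin-9-one (5α-H, 8β-H) | O=C1[C@H](C)CC[C@H]2C(C)(C)[C@H](O)CC[C@]12C | intermediate
13 | 4′,4′,8′α,10′β-tetramethyl-9′-methylene-trans-decalin-3′α-ol (methylene carbon = C12) | C=C1[C@H](C)CC[C@H]2C(C)(C)[C@H](O)CC[C@]12C | intermediate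
14 | C12-(9-BBN) borane, O3′-(9-BBN) borinate of 13 (9′α-H) | C(B3C4CCCC3CCC4)[C@H]1[C@H](C)CC[C@H]2C(C)(C)[C@H](OB5C6CCCC5CCC6)CC[C@]12C | intermediate
15 | 9′β-(hydroxymethyl)-4′,4′,8′α,10′β-tetramethyl-trans-decalin-3′α-ol (5′α-H, 9′α-H) | OC[C@H]1[C@H](C)CC[C@H]2C(C)(C)[C@H](O)CC[C@]12C | intermediate
16 | 9′β-(iodomethyl)-4′,4′,8′α,10′β-tetramethyl-trans-decalin-3′α-ol | IC[C@H]1[C@H](C)CC[C@H]2C(C)(C)[C@H](O)CC[C@]12C | intermediate
17 | 3-(trimethylsilyloxy)-2-ene enol ether of 10 | CC1=CC[C@H]2C(C)(C)C(O[Si](C)(C)C)=CC[C@]2(C)C1=O | intermediate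
18 | 3-(trimethylsilyloxy)-9-methylene-2,7-diene | CC1=CC[C@H]2C(C)(C)C(O[Si](C)(C)C)=CC[C@]2(C)C1=C | intermediate
19 | 4,4,8,10-tetramethyl-9-methylene-trans-decal-7-en-3-one (5α-H, 10β-CH3; methylene carbon = C11) | CC1=CC[C@H]2C(C)(C)C(=O)CC[C@]2(C)C1=C | intermediate
20 | 4,4,8,10-tetramethyl-9-methylene-trans-decal-7-en-3α-ol | CC1=CC[C@H]2C(C)(C)[C@H](O)CC[C@]2(C)C1=C | intermediate
21 | C11-(9-BBN) borane, O3-(9-BBN) borinate from 20 (9α-H) | CC1=CC[C@H]2C(C)(C)[C@H](OB3C4CCCC3CCC4)CC[C@]2(C)[C@H]1CB5C6CCCC5CCC6 | intermediate
22 | CNP0194061.3: 9β-[2-(3′α-hydroxy-4′,4′,8′α,10′β-tetramethyl-trans-decalin-9′β-yl)ethyl]-4,4,8,10β-tetramethyl-trans-decal-7-en-3α-ol (5α, 9α, 5′α, 8′β, 9′α-H) | CC1=CC[C@H]2C(C)(C)[C@H](O)CC[C@]2(C)[C@H]1CC[C@H]1[C@H](C)CC[C@H]2C(C)(C)[C@H](O)CC[C@]12C | target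

Total step count: 12. Longest linear sequence: 10 steps (steps 1–9, then step 12).

**Steps most likely to fail**

Step 4 (proposed cascade). The first alkylpalladium may be reduced by formate before it meets the alkyne. A free C1 radical may ring-expand through the C9 carbonyl (Dowd–Beckwith-type). The alkenylpalladium may be reduced before it closes onto the hindered isopropenyl carbon, or palladium hydride may reduce the enone. The fallback uses known reactions and a different bond set (C10–C1 by alkylation, C3–C4 by radical addition to an aldehyde). It sets out from 3: LiN(i-Pr)2 and then propargyl bromide should give 6-methyl-6-(prop-2-ynyl)carvone F1, with the propargyl group trans to the isopropenyl group. Dicyclohexylborane adds to the terminal alkyne to give the alkenylborane F2 (not isolated), and NaBO3·4H2O oxidises it to the 3-oxopropyl ketone F3. Fe(acac)3 and PhSiH3 in EtOH transfer a hydrogen atom to the isopropenyl group, and the tertiary C4 radical adds 6-exo to the aldehyde, giving the 3-hydroxy enone F4 as a C3 epimer mixture. Dess–Martin oxidation returns to the route at 10.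

Step 12 (fragment union). The β-branched borane may transmetalate slowly and the hindered iodide may eliminate to alkene 13 or be reduced. The fallback is a Julia–Kocienski olefination followed by diimide reduction, setting out from 16 and 20. From 16, 1-phenyl-1H-tetrazole-5-thiol and K2CO3 in DMF give the sulfide F5, and (NH4)6Mo7O24 with H2O2 gives the sulfone F6. From 20, 9-BBN-H (through 21) and then NaBO3·4H2O give the 9β-hydroxymethyl dienol F7, and TEMPO with PhI(OAc)2 oxidises only the primary alcohol to the aldehyde F8. KN(SiMe3)2 (excess, to cover the free hydroxyl groups) in DME at −60 °C, added to the mixture of F6 and F8, should give the (E)-C11=C12 alkene F9. Diimide (TsNHNH2, NaOAc, DME–H2O, reflux) reduces the disubstituted alkene and spares the trisubstituted C7=C8, returning at 22.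

Step 10 (methylenation of the enone). The basic ylide may deprotonate the hindered enone at its γ-position instead of adding, or the silyl enol ether may be lost early so that C3 competes. The fallback is a Peterson olefination through an organocerium, setting out from 10. Silyl enol ether 17 is formed as in step 10, and Me3SiCH2Li with CeCl3 in THF at −78 °C adds to the C9 carbonyl; a cold quench with aqueous NaHCO3 gives the β-hydroxysilane F10, which keeps the silyl enol ether. KH in THF then effects the syn-elimination to the exocyclic alkene and returns at 18, which K2CO3 in MeOH converts into 19 as in step 10.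

**Further compounds**
F1 | step 4 | 6-methyl-6-(prop-2-ynyl)carvone, propargyl trans to isopropenyl | CC1=CC[C@@H](C(C)=C)[C@](C)(CC#C)C1=O
F2 | step 4 | (E)-alkenyl(dicyclohexyl)borane from F1 | CC1=CC[C@@H](C(C)=C)[C@](C)(C/C=C/B(C2CCCCC2)C2CCCCC2)C1=O
F3 | step 4 | 6-methyl-6-(3-oxopropyl)carvone | CC1=CC[C@@H](C(C)=C)[C@](C)(CCC=O)C1=O
F4 | step 4 | 3-hydroxy-4,4,8,10-tetramethyl-trans-decal-7-en-9-one, C3 epimers | CC1=CC[C@H]2C(C)(C)C(O)CC[C@]2(C)C1=O
F5 | step 12 | 1-phenyl-1H-tetrazol-5-yl sulfide of the saturated half | C(Sc1nnnn1-c1ccccc1)[C@H]1[C@H](C)CC[C@H]2C(C)(C)[C@H](O)CC[C@]12C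
F6 | step 12 | 1-phenyl-1H-tetrazol-5-yl sulfone of the saturated half | C(S(=O)(=O)c1nnnn1-c1ccccc1)[C@H]1[C@H](C)CC[C@H]2C(C)(C)[C@H](O)CC[C@]12C
F7 | step 12 | 9β-(hydroxymethyl)-4,4,8,10-tetramethyl-trans-decal-7-en-3α-ol | CC1=CC[C@H]2C(C)(C)[C@H](O)CC[C@]2(C)[C@H]1CO
F8 | step 12 | 3α-hydroxy-4,4,8,10-tetramethyl-trans-decal-7-ene-9β-carbaldehyde | CC1=CC[C@H]2C(C)(C)[C@H](O)CC[C@]2(C)[C@H]1C=O
F9 | step 12 | (E)-11,12-didehydro derivative of 22 | CC1=CC[C@H]2C(C)(C)[C@H](O)CC[C@]2(C)[C@H]1/C=C/[C@H]1[C@H](C)CC[C@H]2C(C)(C)[C@H](O)CC[C@]12C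
F10 | step 10 | 9-hydroxy-4,4,8,10-tetramethyl-3-(trimethylsilyloxy)-9-(trimethylsilylmethyl)-trans-decal-2,7-diene, either C9 epimer | CC1=CC[C@H]2C(C)(C)C(O[Si](C)(C)C)=CC[C@]2(C)C1(O)C[Si](C)(C)C
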